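**Retrosynthetic overview**
1. Pestaphilone D (33) comes from desilylation and DDQ dehydrogenation of the 3H-isochromenone 31, whose pyran ring closes by 6π-oxa-electrocyclisation of a (2Z,4E)-dienal.
2. The dienal comes from Negishi coupling of an (E)-alkenylzinc (from epoxy-alkyne 15) with the β-triflyloxy enal 25; the cyclohexenone is then closed by an intramolecular Claisen (Dieckmann-type) acylation onto a lactate-derived dioxolanone.
3. 25 comes from (R)-lactic acid (C-7 by Seebach self-regeneration, C-8 by Felkin–Anh reduction) and 5-methylisoxazole-4-carbonyl chloride (masked C-1/C-8a/C-4a/C-5).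
4. 15 comes from ethyl (S)-3-hydroxybutanoate (Fráter–Seebach, side-chain stereodiad) and (S)-but-3-yn-2-ol (relay carbinol that directs the vanadium epoxidation and is then oxidised away).
5. Ring order: epoxide → monocyclic 2H-pyran (electrocyclisation) → cyclohexenone → bicyclic 2H-pyran (electrocyclisation) → 6H-isochromen-6-one.

Notation: TBS = tert-butyldimethylsilyl; R = (2E,4R,5S)-5-(TBSO)-4-methylhex-2-en-2-yl; Ep = the trans 3-R-2-methyloxiran-2-yl group in the spatial configuration drawn in 13 and kept to the target; Diox = (2R,5S)-2-tert-butyl-5-methyl-4-oxo-1,3-dioxolan-5-yl; core atoms carry isochromene numbers (C-1, O-2, C-3 … C-8a).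

**Route**

Step 1
Reactants: 1 ethyl (S)-3-hydroxybutanoate
Product: 2 ethyl (2S,3S)-3-hydroxy-2-methylbutanoate
Conditions: LiN(i-Pr)2 (2.2 equiv), THF, −50 → −20 °C; MeI, DMPU, −50 → 0 °C
Reagents that add atoms: iodomethane, CI
Why: Fráter–Seebach alkylation, in which the chelated lithium alkoxide–enolate dianion is methylated anti to the C-3 methyl so that the bought C-3 centre sets C-2 (anti, about 95:5).

Step 2
Reactants: 2 ethyl (2S,3S)-3-hydroxy-2-methylbutanoate
Product: 3 ethyl (2S,3S)-3-(TBSO)-2-methylbutanoate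
Conditions: TBSCl, imidazole, DMF, rt
Reagents that add atoms: tert-butyldimethylsilyl chloride, CC(C)(C)[Si](C)(C)Cl
Why: Standard silyl ether protection of the secondary alcohol, with no stereocentre touched.

Step 3
Reactants: 3 ethyl (2S,3S)-3-(TBSO)-2-methylbutanoate
Product: 4 (2S,3S)-3-(TBSO)-2-methylbutanal
Conditions: i-Bu2AlH (1.1 equiv), CH2Cl2, −78 °C
Reagents that add atoms: none
Why: Partial ester reduction that stops at the tetrahedral aluminium hemiacetal at −78 °C and releases the aldehyde on work-up without α-epimerisation.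

Step 4
Reactants: 4 (2S,3S)-3-(TBSO)-2-methylbutanal
Product: 5 tert-butyl{[(2S,3R)-5,5-dibromo-3-methylpent-4-en-2-yl]oxy}dimethylsilane
Conditions: CBr4, PPh3, CH2Cl2, 0 °C
Reagents that add atoms: carbon tetrabromide, BrC(Br)(Br)Br
Why: Corey–Fuchs (Ramirez) dibromo-olefination under near-neutral conditions that leave the α-stereocentre intact.

Step 5
Reactants: 5 tert-butyl{[(2S,3R)-5,5-dibromo-3-methylpent-4-en-2-yl]oxy}dimethylsilane
Product: 6 tert-butyldimethyl{[(2S,3R)-3-methylhex-4-yn-2-yl]oxy}silane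
Conditions: n-BuLi (2.1 equiv), THF, −78 → 0 °C; MeI, DMPU, 0 °C → rt
Reagents that add atoms: iodomethane, CI
Why: Second stage of the Corey–Fuchs sequence (Br/Li exchange, Fritsch–Buttenberg–Wiechell rearrangement to the lithium acetylide, C-methylation) gives the 2-alkyne.

Step 6
Reactants: 6 tert-butyldimethyl{[(2S,3R)-3-methylhex-4-yn-2-yl]oxy}silane
Product: 8 tert-butyl{[(2S,3R,4E)-5-iodo-3-methylhex-4-en-2-yl]oxy}dimethylsilane, via alkenylzirconocene chloride 7 (not isolated)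
Conditions: Cp2Zr(H)Cl (1.5 equiv), THF, 50 °C; I2, 0 °C
Reagents that add atoms: iodine, II
Why: Hydrozirconation (syn addition, zirconium settling on the less hindered methyl-bearing carbon on warming) and iodinolysis with retention give the (E)-trisubstituted vinyl iodide.

Step 7
Reactants: 9 (S)-but-3-yn-2-ol; 8 tert-butyl{[(2S,3R,4E)-5-iodo-3-methylhex-4-en-2-yl]oxy}dimethylsilane
Product: 11 (2S,3E,5E,7R,8S)-8-(TBSO)-3,5,7-trimethylnona-3,5-dien-2-ol, via alkenylalane 10 (not isolated)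
Conditions: 9, AlMe3 (3 equiv), Cp2ZrCl2 (0.25 equiv), CH2Cl2, 0 °C → rt; then 8, ZnCl2, Pd(PPh3)4 (5 mol%), THF, rt
Reagents that add atoms: trimethylaluminium, C[Al](C)C
Why: Negishi zirconium-catalysed syn-carboalumination (methyl to the internal carbon) followed by Pd-catalysed alkenyl–alkenyl cross-coupling with retention at both partners builds the (3E,5E)-dienol without touching the bought carbinol centre.

Step 8
Reactants: 11 (2S,3E,5E,7R,8S)-8-(TBSO)-3,5,7-trimethylnona-3,5-dien-2-ol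
Product: 12 (S)-1-(Ep)ethan-1-ol (erythro epoxy alcohol)
Conditions: VO(acac)2 (5 mol%), t-BuOOH, CH2Cl2, 0 °C → rt
Reagents that add atoms: tert-butyl hydroperoxide, CC(C)(C)OO
Why: Hydroxyl-directed vanadium epoxidation of the allylic alkene only, in which A(1,2) strain between the carbinol methyl and the C-3 methyl fixes the reactive conformer so that the (S)-carbinol sets both epoxide centres (erythro, typically ≥ 95:5).

Step 9
Reactants: 12 (S)-1-(Ep)ethan-1-ol
Product: 13 1-[(2R,3S)-3-R-2-methyloxiran-2-yl]ethan-1-one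
Conditions: Dess–Martin periodinane, NaHCO3, CH2Cl2, 0 °C → rt
Reagents that add atoms: none
Why: Buffered Dess–Martin oxidation removes the relay carbinol centre and gives the methyl ketone, whose α-carbon is quaternary and cannot epimerise.

Step 10
Reactants: 13 1-[(2R,3S)-3-R-2-methyloxiran-2-yl]ethan-1-one
Product: 15 ethynyl epoxide Ep–C≡CH, via enol phosphate 14 (not isolated)
Conditions: LiN(i-Pr)2 (1.1 equiv), THF, −78 °C; ClP(O)(OEt)2; LiN(i-Pr)2 (2.3 equiv), −78 → −20 °C
Reagents that add atoms: none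
Why: Negishi enol-phosphate elimination, in which the only enolisable position (CH3) gives the enol phosphate and base-induced β-elimination at low temperature gives the terminal alkyne with the epoxide untouched.

Step 11
Reactants: 16 (R)-lactic acid; 17 pivalaldehyde
Product: 18 (2R,5R)-2-tert-butyl-5-methyl-1,3-dioxolan-4-one (cis)
Conditions: TsOH·H2O (cat.), H2SO4 (cat.), pentane, reflux (Dean–Stark); recrystallisation at −78 °C
Reagents that add atoms: none
Why: Seebach acetalisation, in which the lactate centre directs the new acetal centre (cis isomer, thermodynamic and crystalline) and so stores the chirality for self-regeneration.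

Step 12
Reactants: 18 (2R,5R)-2-tert-butyl-5-methyl-1,3-dioxolan-4-one; 19 5-methylisoxazole-4-carbonyl chloride
Product: 20 (5-methylisoxazol-4-yl)(Diox)methanone
Conditions: LiN(i-Pr)2, THF, −78 °C; 19, −78 °C
Reagents that add atoms: none
Why: Seebach self-regeneration of stereocentres, in which C-acylation of the dioxolanone lithium enolate occurs anti to the t-Bu group so that the acyl group replaces the lactate hydrogen with net retention and fixes quaternary C-7.

Step 13
Reactants: 20 (5-methylisoxazol-4-yl)(Diox)methanone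
Product: 21 (R)-(5-methylisoxazol-4-yl)(Diox)methanol
Conditions: NaBH4, THF/MeOH, −78 → −40 °C
Reagents that add atoms: none
Why: Polar Felkin–Anh reduction, in which hydride attacks anti to the ring C–O bond past the small methyl group and gives mainly the (R)-carbinol, i.e. the 7,8-trans-diol relationship controlled by C-7.

Step 14
Reactants: 21 (R)-(5-methylisoxazol-4-yl)(Diox)methanol
Product: 22 (R)-(5-methylisoxazol-4-yl)(Diox)methyl TBS ether
Conditions: TBSOTf, 2,6-lutidine, CH2Cl2, 0 °C → rt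
Reagents that add atoms: tert-butyldimethylsilyl triflate, CC(C)(C)[Si](C)(C)OS(=O)(=O)C(F)(F)F
Why: Silyl triflate silylation, needed for the hindered neopentylic alcohol.

Step 15
Reactants: 22 (R)-(5-methylisoxazol-4-yl)(Diox)methyl TBS ether
Product: 23 (3Z,4R)-3-(aminomethylidene)-4-(TBSO)-4-(Diox)butan-2-one
Conditions: H2 (1 atm), Pd on carbon (10 wt% Pd), EtOH, rt
Reagents that add atoms: none
Why: Hydrogenolysis of the isoxazole N–O bond unmasks the regiodefined β-keto aldehyde as its hydrogen-bonded (Z)-enaminone.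

Step 16
Reactants: 23 (3Z,4R)-3-(aminomethylidene)-4-(TBSO)-4-(Diox)butan-2-one
Product: 25 (2Z)-2-[(R)-(TBSO)(Diox)methyl]-3-(triflyloxy)but-2-enal, via O-triflyl iminium triflate 24 (not isolated)
Conditions: Tf2O, 2,6-di-tert-butyl-4-methylpyridine, CH2Cl2, −78 °C; aq. NaHCO3, THF, 0 °C
Reagents that add atoms: trifluoromethanesulfonic anhydride, O=S(=O)(OS(=O)(=O)C(F)(F)F)C(F)(F)F; water, O
Why: O-Sulfonylation of the vinylogous amide oxygen gives a 3-triflyloxy-propeniminium ion whose hydrolysis releases the aldehyde, the chelated (Z)-geometry placing OTf cis to CHO.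

Step 17
Reactants: 15 ethynyl epoxide Ep–C≡CH; 25 (2Z)-2-[(R)-(TBSO)(Diox)methyl]-3-(triflyloxy)but-2-enal
Product: 29 5-[(R)-(TBSO)(Diox)methyl]-4-methyl-2-(Ep)-2H-pyran (both C-2 epimers), via alkenylzirconocene chloride 26 (not isolated), via alkenylzinc chloride 27 (not isolated), via dienal 28 (not isolated)
Conditions: 15, Cp2Zr(H)Cl, THF, rt; ZnCl2, 0 °C; 25, Pd(PPh3)4 (5 mol%), rt
Reagents that add atoms: none
Why: Hydrozirconation, transmetalation and Negishi coupling give the (2Z,4E)-dienal, which undergoes thermal disrotatory 6π-oxa-electrocyclisation to the 2H-pyran (favoured by the congested tetrasubstituted dienal), the new C-2 centre being inconsequential.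

Step 18
Reactants: 29 5-[(R)-(TBSO)(Diox)methyl]-4-methyl-2-(Ep)-2H-pyran
Product: 31 (7S,8R)-8-(TBSO)-7-hydroxy-7-methyl-3-(Ep)-3,5,7,8-tetrahydro-6H-isochromen-6-one (both C-3 epimers; used crude), via cyclohexenone dienal 30 (not isolated)
Conditions: LiN(SiMe3)2 (2.2 equiv), THF (0.01 M), −78 → −30 °C; AcOH, −78 °C → rt
Reagents that add atoms: none
Why: The 2H-pyran reacts through its ring-opened (2Z,4E)-dienal valence tautomer, whose C-4a methyl gives a vinylogous enolate that performs an intramolecular Claisen (Dieckmann-type) acylation on the dioxolanone carbonyl with loss of pivalaldehyde to free the C-7 hydroxyl, and kinetic protonation followed by 6π-oxa-electrocyclisation closes the bicyclic 2H-pyran with C-7 and C-8 untouched.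

Step 19
Reactants: 31 (7S,8R)-8-(TBSO)-7-hydroxy-7-methyl-3-(Ep)-3,5,7,8-tetrahydro-6H-isochromen-6-one
Product: 32 (7S,8R)-8-(TBSO)-7-hydroxy-7-methyl-3-(Ep)-7,8-dihydro-6H-isochromen-6-one (bis-TBS pestaphilone D)
Conditions: DDQ (1.2 equiv), NaHCO3, CH2Cl2, 0 °C → rt
Reagents that add atoms: none
Why: DDQ dehydrogenation, in which hydride is abstracted from C-3 of the 2H-pyran (allylic and α to oxygen) and the pyrylium-type cation loses the acidic C-5 proton to give the cross-conjugated chromophore, erasing the C-3 centre.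

Step 20
Reactants: 32 bis-TBS pestaphilone D
Product: 33 pestaphilone D
Conditions: Bu4NF, AcOH (1:1), THF, 0 °C → rt
Reagents that add atoms: none
Why: Buffered fluoride desilylation removes both silyl ethers without opening the vinyl epoxide or adding to the chromophore.

**Compound list**

1 | ethyl (S)-3-hydroxybutanoate | CCOC(=O)C[C@H](C)O | starting material
2 | ethyl (2S,3S)-3-hydroxy-2-methylbutanoate | C[C@H](O)[C@H](C)C(=O)OCC | intermediate
3 | ethyl (2S,3S)-3-(TBSO)-2-methylbutanoate | C[C@H](O[Si](C)(C)C(C)(C)C)[C@H](C)C(=O)OCC | intermediate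
4 | (2S,3S)-3-(TBSO)-2-methylbutanal | C[C@H](O[Si](C)(C)C(C)(C)C)[C@H](C)C=O | intermediate
5 | tert-butyl{[(2S,3R)-5,5-dibromo-3-methylpent-4-en-2-yl]oxy}dimethylsilane | C[C@H](O[Si](C)(C)C(C)(C)C)[C@H](C)C=C(Br)Br | intermediate
6 | tert-butyldimethyl{[(2S,3R)-3-methylhex-4-yn-2-yl]oxy}silane | C[C@H](O[Si](C)(C)C(C)(C)C)[C@H](C)C#CC | intermediate
7 | chlorobis(cyclopentadienyl)[(2E,4R,5S)-5-(TBSO)-4-methylhex-2-en-2-yl]zirconium | C[C@H](O[Si](C)(C)C(C)(C)C)[C@H](C)/C=C(\C)[Zr](Cl)(C1C=CC=C1)C1C=CC=C1 | intermediate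
8 | tert-butyl{[(2S,3R,4E)-5-iodo-3-methylhex-4-en-2-yl]oxy}dimethylsilane | C[C@H](O[Si](C)(C)C(C)(C)C)[C@H](C)/C=C(\C)I | intermediate
9 | (S)-but-3-yn-2-ol | C[C@H](O)C#C | starting material
10 | [(1E,3S)-3-[(dimethylalumanyl)oxy]-2-methylbut-1-en-1-yl]dimethylalumane | C[C@H](O[Al](C)C)/C(C)=C/[Al](C)C | intermediate
11 | (2S,3E,5E,7R,8S)-8-(TBSO)-3,5,7-trimethylnona-3,5-dien-2-ol | C[C@H](O)/C(C)=C/C(C)=C/[C@@H](C)[C@H](C)O[Si](C)(C)C(C)(C)C | intermediate
12 | (S)-1-(Ep)ethan-1-ol, erythro | C[C@H](O)[C@]1(C)O[C@H]1/C(C)=C/[C@@H](C)[C@H](C)O[Si](C)(C)C(C)(C)C | intermediate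
13 | 1-[(2R,3S)-3-R-2-methyloxiran-2-yl]ethan-1-one | CC(=O)[C@]1(C)O[C@H]1/C(C)=C/[C@@H](C)[C@H](C)O[Si](C)(C)C(C)(C)C | intermediate
14 | 1-(Ep)ethenyl diethyl phosphate | C=C(OP(=O)(OCC)OCC)[C@]1(C)O[C@H]1/C(C)=C/[C@@H](C)[C@H](C)O[Si](C)(C)C(C)(C)C | intermediate
15 | ethynyl epoxide Ep–C≡CH | C#C[C@]1(C)O[C@H]1/C(C)=C/[C@@H](C)[C@H](C)O[Si](C)(C)C(C)(C)C | intermediate
16 | (R)-lactic acid | C[C@@H](O)C(=O)O | starting material
17 | pivalaldehyde | CC(C)(C)C=O | starting material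
18 | (2R,5R)-2-tert-butyl-5-methyl-1,3-dioxolan-4-one | C[C@H]1O[C@@H](C(C)(C)C)OC1=O | intermediate
19 | 5-methylisoxazole-4-carbonyl chloride | Cc1oncc1C(Cl)=O | starting material
20 | (5-methylisoxazol-4-yl)(Diox)methanone | C[C@@]1(C(=O)c2cnoc2C)O[C@@H](C(C)(C)C)OC1=O | intermediate
21 | (R)-(5-methylisoxazol-4-yl)(Diox)methanol | C[C@@]1([C@H](O)c2cnoc2C)O[C@@H](C(C)(C)C)OC1=O | intermediate
22 | TBS ether of 21 | C[C@@]1([C@H](O[Si](C)(C)C(C)(C)C)c2cnoc2C)O[C@@H](C(C)(C)C)OC1=O | intermediate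
23 | (3Z,4R)-3-(aminomethylidene)-4-(TBSO)-4-(Diox)butan-2-one | C[C@@]1([C@H](O[Si](C)(C)C(C)(C)C)/C(C(C)=O)=C/N)O[C@@H](C(C)(C)C)OC1=O | intermediate
24 | (2E)-2-[(R)-(TBSO)(Diox)methyl]-3-(triflyloxy)but-2-en-1-iminium triflate | C[C@@]1([C@H](O[Si](C)(C)C(C)(C)C)/C(C=[NH2+])=C(\C)OS(=O)(=O)C(F)(F)F)O[C@@H](C(C)(C)C)OC1=O.[O-]S(=O)(=O)C(F)(F)F | intermediate
25 | (2Z)-2-[(R)-(TBSO)(Diox)methyl]-3-(triflyloxy)but-2-enal | C[C@@]1([C@H](O[Si](C)(C)C(C)(C)C)/C(C=O)=C(\C)OS(=O)(=O)C(F)(F)F)O[C@@H](C(C)(C)C)OC1=O | intermediate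
26 | chlorobis(cyclopentadienyl)[(E)-2-(Ep)ethenyl]zirconium | Cl[Zr](/C=C/[C@]1(C)O[C@H]1/C(C)=C/[C@@H](C)[C@H](C)O[Si](C)(C)C(C)(C)C)(C1C=CC=C1)C1C=CC=C1 | intermediate
27 | chloro[(E)-2-(Ep)ethenyl]zinc | Cl[Zn]/C=C/[C@]1(C)O[C@H]1/C(C)=C/[C@@H](C)[C@H](C)O[Si](C)(C)C(C)(C)C | intermediate
28 | (2Z,4E)-2-[(R)-(TBSO)(Diox)methyl]-3-methyl-5-(Ep)penta-2,4-dienal | C[C@@]1([C@H](O[Si](C)(C)C(C)(C)C)/C(C=O)=C(C)/C=C/[C@]2(C)O[C@H]2/C(C)=C/[C@@H](C)[C@H](C)O[Si](C)(C)C(C)(C)C)O[C@@H](C(C)(C)C)OC1=O | intermediate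
29 | 5-[(R)-(TBSO)(Diox)methyl]-4-methyl-2-(Ep)-2H-pyran, both C-2 epimers | C[C@@]1([C@H](O[Si](C)(C)C(C)(C)C)C2=COC(C=C2C)[C@]3(C)O[C@H]3/C(C)=C/[C@@H](C)[C@H](C)O[Si](C)(C)C(C)(C)C)O[C@@H](C(C)(C)C)OC1=O | intermediate
30 | (5S,6R)-6-(TBSO)-5-hydroxy-5-methyl-4-oxo-2-[(E)-2-(Ep)ethenyl]cyclohex-1-ene-1-carbaldehyde | O=CC1=C(/C=C/[C@]2(C)O[C@H]2/C(C)=C/[C@@H](C)[C@H](C)O[Si](C)(C)C(C)(C)C)CC(=O)[C@@](C)(O)[C@@H]1O[Si](C)(C)C(C)(C)C | intermediate
31 | (7S,8R)-8-(TBSO)-7-hydroxy-7-methyl-3-(Ep)-3,5,7,8-tetrahydro-6H-isochromen-6-one, both C-3 epimers | O=C1CC2=CC(OC=C2[C@@H](O[Si](C)(C)C(C)(C)C)[C@]1(C)O)[C@]3(C)O[C@H]3/C(C)=C/[C@@H](C)[C@H](C)O[Si](C)(C)C(C)(C)C | intermediate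
32 | (7S,8R)-8-(TBSO)-7-hydroxy-7-methyl-3-[(2R,3S)-3-R-2-methyloxiran-2-yl]-7,8-dihydro-6H-isochromen-6-one | C/C(=C\[C@@H](C)[C@H](C)O[Si](C)(C)C(C)(C)C)[C@@H]1O[C@@]1(C)C1=CC2=CC(=O)[C@@](C)(O)[C@H](O[Si](C)(C)C(C)(C)C)C2=CO1 | intermediate
33 | pestaphilone D | C/C(=C\[C@@H](C)[C@H](C)O)[C@@H]1O[C@@]1(C)C1=CC2=CC(=O)[C@@](C)(O)[C@H](O)C2=CO1 | target

**Totals**
Total step count: 20. Longest linear sequence: 14 (steps 1–10, then 17–20).

**Three steps most likely to fail**

Step 13 (facial selectivity of the ketone reduction is predicted by model, not by precedent; the 8-epimer would lead to the cis-diol). Fallback: reverse the polarity of the C-7/C-8 bond construction and use chelation control. Setting out from 18, the lithium enolate is formylated with N-formylmorpholine to give (2R,5S)-2-tert-butyl-5-methyl-4-oxo-1,3-dioxolane-5-carbaldehyde F1. Separately, 4-iodo-5-methylisoxazole is converted with i-PrMgCl·LiCl (THF, −40 °C) into (5-methylisoxazol-4-yl)magnesium chloride F2. F2 adds to F1 at −78 °C through the five-membered magnesium chelate between the aldehyde oxygen and the ring ether oxygen, from the convex methyl-bearing face, to give 21, where the route is rejoined.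

Step 16 (O-triflation of a primary vinylogous amide may be diverted to N-sulfonylation or give E/Z mixtures). Fallback: setting out from 23, transamination with Me2NH·HCl and Et3N in EtOH at 60 °C gives (4R)-3-[(dimethylamino)methylidene]-4-(TBSO)-4-(Diox)butan-2-one F3. POCl3 (CH2Cl2, 0 °C; chloro-iminium formation of the Vilsmeier–Arnold type) and buffered hydrolysis convert it into (2Z)-3-chloro-2-[(R)-(TBSO)(Diox)methyl]but-2-enal F4. F4 takes the place of 25 in the Negishi coupling (Pd(t-Bu3P)2 as catalyst for the vinyl chloride), and the route is rejoined at 29.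

Step 18 (the trienolate may lose the 8-silyloxy group by E1cB elimination, or condense intermolecularly, before it acylates). Fallback: oxidise before ring closure and acylate without strong base. Setting out from 29, DDQ with 2,6-lutidine (CH2Cl2, 0 °C) abstracts hydride from C-2 of the 2H-pyran, and the 4-methylpyrylium ion is deprotonated to the neutral anhydrobase 5-[(R)-(TBSO)(Diox)methyl]-4-methylidene-2-(Ep)-4H-pyran F5. On warming in toluene (80 °C) the exocyclic enol-ether carbon of F5 is acylated intramolecularly by the dioxolanone, pivalaldehyde is lost, and the product is 32, where the route is rejoined.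

**Further compounds**
F1 | step 13 | (2R,5S)-2-tert-butyl-5-methyl-4-oxo-1,3-dioxolane-5-carbaldehyde | C[C@@]1(C=O)O[C@@H](C(C)(C)C)OC1=O
F2 | step 13 | (5-methylisoxazol-4-yl)magnesium chloride | Cc1oncc1[Mg]Cl
F3 | step 16 | (4R)-3-[(dimethylamino)methylidene]-4-(TBSO)-4-(Diox)butan-2-one | C[C@@]1([C@H](O[Si](C)(C)C(C)(C)C)C(C(C)=O)=CN(C)C)O[C@@H](C(C)(C)C)OC1=O
F4 | step 16 | (2Z)-3-chloro-2-[(R)-(TBSO)(Diox)methyl]but-2-enal | C[C@@]1([C@H](O[Si](C)(C)C(C)(C)C)/C(C=O)=C(\C)Cl)O[C@@H](C(C)(C)C)OC1=O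
F5 | step 18 | 5-[(R)-(TBSO)(Diox)methyl]-4-methylidene-2-(Ep)-4H-pyran | C[C@@]1([C@H](O[Si](C)(C)C(C)(C)C)C2=COC(=CC2=C)[C@]3(C)O[C@H]3/C(C)=C/[C@@H](C)[C@H](C)O[Si](C)(C)C(C)(C)C)O[C@@H](C(C)(C)C)OC1=O
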